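Early in both earlier runs L jumps, then creeps towards a plateau, and the bend between the two is what I am examined on.

| setting | red | blue | delta | theta |
|---|---|---|---|---|
| X | 0.12 M | 0.47 M | 0.30 M | 0.084 M |
| temperature | 58 °C | 74 °C |  |  |
| remark | run made earlier | run made earlier | at 50 °C throughout | at 80 °C until 80 min, from then on at 50 °C |
| time |  |  | 4.0 h | 4.0 h |

| run | time / h | L / % |
|---|---|---|
| red | 0.500 | 20.7 |
| red | 1.33 | 35.1 |
| red | 2.50 | 42.5 |
| red | 4.00 | 47.5 |
| red | 6.00 | 51.6 |
| red | 8.00 | 53.1 |
| blue | 0.250 | 42.0 |
| blue | 0.333 | 45.9 |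
| blue | 0.500 | 49.9 |
| blue | 0.833 | 52.5 |
| blue | 1.33 | 54.6 |
| blue | 2.00 | 54.7 |
| blue | 3.00 | 55.0 |

(readings scatter by 0.3 percentage points)

* the flask that ends with the higher amount of L, in percent of the X charged, or "neither" when 2 percentage points or less lies between them (delta / theta / neither)
* final L, as a percentage of the X charged, in delta
* final L, as a percentage of the X charged, in theta

- the earlier runs were read with a standard deviation of 0.3 percentage points

*Where does the creep end?* The blue run holds 55.0 % at its last reading, so I set the plateau at 55.0 %.

*How fast is the creep?* I take the gap to the plateau as shrinking exponentially. The red run gives 0.372 h⁻¹ and the blue run 2.14 h⁻¹.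

*Where does it start?* Running each tail back to zero time gives a burst of L: 23.3 % in red, 40.1 % in blue.

*What do you carry from that?* The burst odds, L from the burst over the rest of the charge. They are a number fitted to each run, not a ratio of rates, and the rest of the charge holds unreacted X as well. Red gives 0.304, blue 0.670.

*Red and blue differ in [X] too. Why step in temperature?* I cannot separate the two settings from these runs. Ignoring [X] is my assumption.

*And delta?* Its 50 °C lies below red by half the red-to-blue step. Stepping the logarithms gives burst odds 0.205 and a creep of 0.155 h⁻¹. My delta ends near 34.6 %.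

*Theta?* Blue read 54.6 % at 1.33 h, and theta is hotter than blue for 80 min. So I expect theta near the plateau.

The forecast says theta, with delta 45 % and theta 53.3 %, on the ground that “order 1.5 fits both runs well”. For delta my number differs from it.

The flasks give theta: delta 33.0 %, theta 55.8 %.

    J ⇌ X (k = 0.0686 min⁻¹, Ea = 114 kJ mol⁻¹)
    L ⇌ J (K = 0.513, k = 0.0122 min⁻¹, Ea = 98.0 kJ mol⁻¹, ΔH = −11.0 kJ mol⁻¹)
    X ⇌ L (K = 3.09, k = 0.130 min⁻¹, Ea = 111 kJ mol⁻¹, ΔH = −29.0 kJ mol⁻¹)
    (constants at 80 °C)

The rest of the charge is X and the hidden J. The same burst odds, 0.205, and the same creep put on a neighbouring flask, delta read at 1.0 h, give 22.5 % of L. That flask stands at 16.3 % of L, with X at 44 % and J at 39.3 %.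

All runs come from a simulation from invented constants; the scatter is artificial.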